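The synthesis rests on the hidden mirror symmetry of the cyclohexadienone ring (C1–C6): without the C2 allyl and C5 methoxy groups, C4 lies on a plane through C1 and C4, flanked by two constitutionally identical enone arms, C2=C3 and C6=C5. The key-step precursor is therefore the symmetric 4-alkyl-4-methoxycyclohexa-2,5-dienone 8, which already carries the (R)-C8 side chain with its guaiacol protected as a TIPS ether. In one operation a chiral copper–boryl catalyst borylates C3 of one arm and the boron enolate is allylated at C2; this fixes C4 and places the allyl group. Boron is later lost to restore C2=C3, and the untouched arm is turned regiospecifically into the C5 enol ether.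

Key step: step 6

Remark: ring atoms keep the target numbering in all intermediates (C1 carbonyl, C2 allyl-bearing, C4 quaternary, C5 methoxy-bearing, C8 the side-chain methine); the guaiacol oxygen is carried as a TIPS ether because an aryl TBS ether is not expected to survive the alkoxides of steps 6 and 10; 1 and 3 are assumed to be purchased; C4 is S in the target, and the same spatial arrangement is named R in 12 and 13 only because the CIP ranking changes.

Step 1
Reactants: 1 4-bromo-2-methoxyphenol
Product: 2 (4-bromo-2-methoxyphenoxy)triisopropylsilane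
Conditions: TIPSCl, imidazole, DMF, rt
Reagents that add atoms: triisopropylsilyl chloride CC(C)[Si](Cl)(C(C)C)C(C)C
Why: Imidazole-promoted silylation of a phenol; the bulky TIPS group is chosen so that the aryl silyl ether should outlast organometallic, oxidative and alkoxide conditions up to the last step.

Step 2
Reactants: 3 1-(benzyloxy)-4-ethynylbenzene; 2 (4-bromo-2-methoxyphenoxy)triisopropylsilane
Product: 5 (E)-2-(4-benzyloxyphenyl)-1-(3-methoxy-4-triisopropylsilyloxyphenyl)prop-1-ene, via alkenylalane 4 (not isolated)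
Conditions: Me3Al, Cp2ZrCl2 (cat.), CH2Cl2, 0 °C → rt; volatiles removed; then 2, ZnCl2, Pd(t-Bu3P)2 (cat.), THF, rt → 50 °C
Reagents that add atoms: trimethylaluminium C[Al](C)C
Why: Zirconium-catalysed methylalumination (Negishi carboalumination) adds methyl and aluminium syn across the terminal alkyne with aluminium at the terminus, and Negishi cross-coupling through zinc and palladium replaces the metal with retention, so the trisubstituted alkene should form as the E isomer only.

Step 3
Reactants: 5 (E)-2-(4-benzyloxyphenyl)-1-(3-methoxy-4-triisopropylsilyloxyphenyl)prop-1-ene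
Product: 6 (R)-2-(4-benzyloxyphenyl)-1-(3-methoxy-4-triisopropylsilyloxyphenyl)propane
Conditions: [Ir(cod)((S)-t-Bu-PHOX)]BArF (1 mol %; ligand antipode if the sense proves opposite), H2 (50 bar), CH2Cl2, rt
Reagents that add atoms: none
Why: Iridium–P,N-catalysed asymmetric hydrogenation of an unfunctionalised (E)-1,2-diarylpropene, the standard substrate class for these catalysts, sets C8 as R through ligand control of the alkene face, while benzyl and silyl ethers are inert.

Step 4
Reactants: 6 (R)-2-(4-benzyloxyphenyl)-1-(3-methoxy-4-triisopropylsilyloxyphenyl)propane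
Product: 7 4-[(2R)-1-(3-methoxy-4-triisopropylsilyloxyphenyl)propan-2-yl]phenol
Conditions: H2 (1 atm), 10% Pd/C, EtOAc, rt
Reagents that add atoms: none
Why: Hydrogenolysis of the benzyl aryl ether frees only the phenol that is to be oxidised; the silyl ether and the C8 centre should be untouched.

Step 5
Reactants: 7 4-[(2R)-1-(3-methoxy-4-triisopropylsilyloxyphenyl)propan-2-yl]phenol
Product: 8 4-methoxy-4-[(2R)-1-(3-methoxy-4-triisopropylsilyloxyphenyl)propan-2-yl]cyclohexa-2,5-dien-1-one
Conditions: PhI(OAc)2, MeOH, 0 °C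
Reagents that add atoms: methanol CO
Why: Oxidative dearomatisation of a para-alkylphenol with a λ3-iodane, the phenoxonium equivalent being captured by solvent methanol at the para carbon; C4 carries two identical arms and is not stereogenic, so a single compound should result.

Step 6
Reactants: 8 4-methoxy-4-[(2R)-1-(3-methoxy-4-triisopropylsilyloxyphenyl)propan-2-yl]cyclohexa-2,5-dien-1-one; 9 bis(pinacolato)diboron; 10 allyl methyl carbonate
Product: 12 (2S,3S,4R)-2-allyl-4-methoxy-4-[(2R)-1-(3-methoxy-4-triisopropylsilyloxyphenyl)propan-2-yl]-3-(4,4,5,5-tetramethyl-1,3,2-dioxaborolan-2-yl)cyclohex-5-en-1-one, via boron dienolate 11 (not isolated)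
Conditions: 9 (1.05 equiv), CuCl (5 mol %), QuinoxP* (6 mol %; ligand hand to be matched to the required arm), LiOt-Bu (10 mol %), THF–DMSO, 0 °C, no proton source; then Pd(PPh3)4 (3 mol %), 10 (1.5 equiv), 0 °C → rt
Reagents that add atoms: bis(pinacolato)diboron (9) CC1(C)OB(OC1(C)C)B1OC(C)(C)C(C)(C)O1; allyl methyl carbonate (10) C=CCOC(=O)OC
Why: Proposed new method: the ligated copper–boryl species formed from the copper alkoxide and 9 adds across one enone arm of 8 with boron at C3, and without a proton source the copper enolate is turned over by 9 to the O-boron dienolate 11; Pd(0) then ionises 10, the methoxide released on decarboxylation activates the boron enolate, and C2 attacks the π-allyl ligand. The closest known reactions are the copper-catalysed enantioselective β-borylation of cyclic enones run aprotically to give boron enolates, desymmetrising copper-catalysed conjugate additions to 4-alkoxy-4-alkylcyclohexadienones, and the Tsuji–Trost allylation of boron enolates. No ring is closed. C4 is set by the chiral ligand, which decides which of the two diastereotopic arms is borylated (the remote C8 centre should exert little bias); C3 is set by the substrate, boron entering anti to the branched C4 alkyl group and syn to the small methoxy group; C2 is set by the substrate, the allyl group entering trans to the new C3–B bond. The step needs arm selectivity, mono-borylation and C-allylation at C2 only: the mirror symmetry of the ring leaves the choice of arm to the catalyst, dienolate 11 is no longer a Michael acceptor so the second arm is masked until 9 is consumed, and the quaternary C4 leaves C2 as the only nucleophilic carbon. Methoxide ends bound to boron, so no free base should remain to equilibrate the ketone and cause a second allylation.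

Step 7
Reactants: 12 (2S,3S,4R)-2-allyl-4-methoxy-4-[(2R)-1-(3-methoxy-4-triisopropylsilyloxyphenyl)propan-2-yl]-3-(4,4,5,5-tetramethyl-1,3,2-dioxaborolan-2-yl)cyclohex-5-en-1-one
Product: 13 (2S,3S,4R)-2-allyl-3-hydroxy-4-methoxy-4-[(2R)-1-(3-methoxy-4-triisopropylsilyloxyphenyl)propan-2-yl]cyclohex-5-en-1-one
Conditions: NaBO3·4H2O, THF–H2O, rt
Reagents that add atoms: sodium perborate (used as the tetrahydrate) [Na+].[Na+].O[B-]1(O)OO[B-](O)(O)OO1
Why: Perborate oxidation of the secondary alkyl pinacol boronate proceeds by 1,2-migration with retention at C3, and this mild oxidant should leave the enone, the allyl group and the aryl silyl ether alone.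

Step 8
Reactants: 13 (2S,3S,4R)-2-allyl-3-hydroxy-4-methoxy-4-[(2R)-1-(3-methoxy-4-triisopropylsilyloxyphenyl)propan-2-yl]cyclohex-5-en-1-one
Product: 15 (2S,3S,4S)-2-allyl-3-hydroxy-4-methoxy-4-[(2R)-1-(3-methoxy-4-triisopropylsilyloxyphenyl)propan-2-yl]-5-(phenylthio)cyclohex-5-en-1-one, via phenylthio ketone 14 (not isolated)
Conditions: PhSH (1.0 equiv), Et3N (cat.), CH2Cl2, 0 °C → rt; then NCS (1.05 equiv), 0 °C → rt; then Et3N
Reagents that add atoms: thiophenol Sc1ccccc1
Why: Base-catalysed thia-Michael addition to the only enone puts sulfur on C5, and chlorination at sulfur followed by Pummerer-type loss of HCl turns the β-phenylthio ketone into the β-phenylthio enone, a known way of oxidising the β-carbon of an enone; the transient C5 centre is uncontrolled and disappears.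

Step 9
Reactants: 15 (2S,3S,4S)-2-allyl-3-hydroxy-4-methoxy-4-[(2R)-1-(3-methoxy-4-triisopropylsilyloxyphenyl)propan-2-yl]-5-(phenylthio)cyclohex-5-en-1-one
Product: 17 (4S)-2-allyl-4-methoxy-4-[(2R)-1-(3-methoxy-4-triisopropylsilyloxyphenyl)propan-2-yl]-5-(phenylthio)cyclohexa-2,5-dien-1-one, via mesylate 16 (not isolated)
Conditions: MsCl, Et3N, CH2Cl2, 0 °C; then DBU, rt
Reagents that add atoms: none
Why: Mesylation of the β-hydroxy ketone and E1cB elimination through the C2 enolate should return the C2=C3 enone with the allyl group on C2; C2 and C3 cease to be stereocentres and the quaternary C4 cannot epimerise.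

Step 10
Reactants: 17 (4S)-2-allyl-4-methoxy-4-[(2R)-1-(3-methoxy-4-triisopropylsilyloxyphenyl)propan-2-yl]-5-(phenylthio)cyclohexa-2,5-dien-1-one
Product: 18 (4S)-2-allyl-4,5-dimethoxy-4-[(2R)-1-(3-methoxy-4-triisopropylsilyloxyphenyl)propan-2-yl]cyclohexa-2,5-dien-1-one
Conditions: NaOMe, MeOH, 0 °C → rt
Reagents that add atoms: sodium methoxide [Na+].[O-]C
Why: Addition–elimination (vinylic substitution) on the vinylogous thioester: methoxide adds to the sulfur-bearing C5 and the much less basic thiolate is expelled, so the new methoxy group can end only at C5.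

Step 11
Reactants: 18 (4S)-2-allyl-4,5-dimethoxy-4-[(2R)-1-(3-methoxy-4-triisopropylsilyloxyphenyl)propan-2-yl]cyclohexa-2,5-dien-1-one
Product: 19 (4S)-2-allyl-4,5-dimethoxy-4-[(2R)-1-(4-hydroxy-3-methoxyphenyl)propan-2-yl]cyclohexa-2,5-dien-1-one
Conditions: TBAF, AcOH, THF, 0 °C
Reagents that add atoms: none
Why: Fluoride cleavage of the aryl triisopropylsilyl ether, buffered with acetic acid so that the dienone is not exposed to free phenoxide; no stereocentre is touched.

Compound list
1 | 4-bromo-2-methoxyphenol | COc1cc(Br)ccc1O | starting material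
2 | (4-bromo-2-methoxyphenoxy)triisopropylsilane | COc1cc(Br)ccc1O[Si](C(C)C)(C(C)C)C(C)C | intermediate
3 | 1-(benzyloxy)-4-ethynylbenzene | C#Cc1ccc(OCc2ccccc2)cc1 | starting material
4 | (E)-[2-(4-benzyloxyphenyl)prop-1-en-1-yl]dimethylalane (methyl and aluminium cis) | C/C(=C\[Al](C)C)c1ccc(OCc2ccccc2)cc1 | intermediate (not isolated)
5 | (E)-2-(4-benzyloxyphenyl)-1-(3-methoxy-4-triisopropylsilyloxyphenyl)prop-1-ene | C/C(=C\c1ccc(O[Si](C(C)C)(C(C)C)C(C)C)c(OC)c1)c1ccc(OCc2ccccc2)cc1 | intermediate
6 | (R)-2-(4-benzyloxyphenyl)-1-(3-methoxy-4-triisopropylsilyloxyphenyl)propane | C[C@H](Cc1ccc(O[Si](C(C)C)(C(C)C)C(C)C)c(OC)c1)c1ccc(OCc2ccccc2)cc1 | intermediate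
7 | 4-[(2R)-1-(3-methoxy-4-triisopropylsilyloxyphenyl)propan-2-yl]phenol | C[C@H](Cc1ccc(O[Si](C(C)C)(C(C)C)C(C)C)c(OC)c1)c1ccc(O)cc1 | intermediate
8 | 4-methoxy-4-[(2R)-1-(3-methoxy-4-triisopropylsilyloxyphenyl)propan-2-yl]cyclohexa-2,5-dien-1-one (C4 not stereogenic) | COC1([C@H](C)Cc2ccc(O[Si](C(C)C)(C(C)C)C(C)C)c(OC)c2)C=CC(=O)C=C1 | intermediate
9 | bis(pinacolato)diboron | CC1(C)OB(OC1(C)C)B1OC(C)(C)C(C)(C)O1 | starting material
10 | allyl methyl carbonate | C=CCOC(=O)OC | starting material
11 | pinacol boron dienolate: (3S,4R)-4-methoxy-4-[(2R)-1-(3-methoxy-4-triisopropylsilyloxyphenyl)propan-2-yl]-3-(pinacolboryl)cyclohexa-1,5-dien-1-yl pinacol borate | O(B1OC(C)(C)C(C)(C)O1)C1=C[C@H](B2OC(C)(C)C(C)(C)O2)[C@@](OC)([C@H](C)Cc2ccc(O[Si](C(C)C)(C(C)C)C(C)C)c(OC)c2)C=C1 | intermediate (not isolated)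
12 | (2S,3S,4R)-2-allyl-4-methoxy-4-[(2R)-1-(3-methoxy-4-triisopropylsilyloxyphenyl)propan-2-yl]-3-(4,4,5,5-tetramethyl-1,3,2-dioxaborolan-2-yl)cyclohex-5-en-1-one (allyl trans to boron, boron cis to the C4 methoxy group) | C=CC[C@H]1[C@H](B2OC(C)(C)C(C)(C)O2)[C@@](OC)([C@H](C)Cc2ccc(O[Si](C(C)C)(C(C)C)C(C)C)c(OC)c2)C=CC1=O | intermediate
13 | (2S,3S,4R)-2-allyl-3-hydroxy-4-methoxy-4-[(2R)-1-(3-methoxy-4-triisopropylsilyloxyphenyl)propan-2-yl]cyclohex-5-en-1-one | C=CC[C@H]1[C@H](O)[C@@](OC)([C@H](C)Cc2ccc(O[Si](C(C)C)(C(C)C)C(C)C)c(OC)c2)C=CC1=O | intermediate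
14 | (2S,3S,4S,5RS)-2-allyl-3-hydroxy-4-methoxy-4-[(2R)-1-(3-methoxy-4-triisopropylsilyloxyphenyl)propan-2-yl]-5-(phenylthio)cyclohexan-1-one (C5 uncontrolled) | C=CC[C@H]1[C@H](O)[C@@](OC)([C@H](C)Cc2ccc(O[Si](C(C)C)(C(C)C)C(C)C)c(OC)c2)C(Sc2ccccc2)CC1=O | intermediate (not isolated)
15 | (2S,3S,4S)-2-allyl-3-hydroxy-4-methoxy-4-[(2R)-1-(3-methoxy-4-triisopropylsilyloxyphenyl)propan-2-yl]-5-(phenylthio)cyclohex-5-en-1-one | C=CC[C@H]1[C@H](O)[C@@](OC)([C@H](C)Cc2ccc(O[Si](C(C)C)(C(C)C)C(C)C)c(OC)c2)C(Sc2ccccc2)=CC1=O | intermediate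
16 | 3-O-methanesulfonate of 15 | C=CC[C@H]1[C@H](OS(C)(=O)=O)[C@@](OC)([C@H](C)Cc2ccc(O[Si](C(C)C)(C(C)C)C(C)C)c(OC)c2)C(Sc2ccccc2)=CC1=O | intermediate (not isolated)
17 | (4S)-2-allyl-4-methoxy-4-[(2R)-1-(3-methoxy-4-triisopropylsilyloxyphenyl)propan-2-yl]-5-(phenylthio)cyclohexa-2,5-dien-1-one | C=CCC1=C[C@@](OC)([C@H](C)Cc2ccc(O[Si](C(C)C)(C(C)C)C(C)C)c(OC)c2)C(Sc2ccccc2)=CC1=O | intermediate
18 | (4S)-2-allyl-4,5-dimethoxy-4-[(2R)-1-(3-methoxy-4-triisopropylsilyloxyphenyl)propan-2-yl]cyclohexa-2,5-dien-1-one | C=CCC1=C[C@@](OC)([C@H](C)Cc2ccc(O[Si](C(C)C)(C(C)C)C(C)C)c(OC)c2)C(OC)=CC1=O | intermediate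
19 | (4S)-2-allyl-4,5-dimethoxy-4-[(2R)-1-(4-hydroxy-3-methoxyphenyl)propan-2-yl]cyclohexa-2,5-dien-1-one | C=CCC1=C[C@@](OC)([C@H](C)Cc2ccc(O)c(OC)c2)C(OC)=CC1=O | target

Total step count: 11. Longest linear sequence: 11 steps (1 → 19; alkyne 3 enters at step 2).

Steps most likely to fail

Step 6 (proposed new method). What may go wrong is failure to intercept the boron enolate cleanly: residual copper–boryl may consume the carbonate as allylboronate, the enolate may be quenched by adventitious protons, or methoxide may trigger elimination across C3–C4 with rearomatisation. The discrimination between the two arms may also fall short. The fallback uses known chemistry, sets out from 8 and returns at 12 by separating the two bond formations. Copper-catalysed enantioselective conjugate borylation of 8 under the usual protic conditions (CuCl, chiral bisphosphine, NaOt-Bu, 9, MeOH, THF) should give the β-boryl enone F1, which is isolated. Kinetic deprotonation at C2, the only sp3 α-carbon, with LiHMDS at −78 °C and alkylation of the lithium enolate with allyl bromide, trans to boron, then gives 12.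

Step 5. The phenoxonium intermediate may lose the C8 proton to give a quinone methide, which adds methanol at C8 and erases that stereocentre. It may also be captured by the electron-rich silyloxy-methoxy arene (spirocyclisation) instead of by methanol. The fallback sets out from 7, returns at 8 and avoids a cationic intermediate. Singlet-oxygen-type para-oxygenation of the phenol (Oxone, NaHCO3, aqueous MeCN) should give the para-hydroperoxy dienone F2. Reduction with Me2S gives the para-quinol F3, and O-methylation of its tertiary hydroxyl (MeI, Ag2O) gives 8.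

Step 8. The chlorosulfonium ion may fragment back to the enone with loss of sulfur, or a second chlorination may occur at C6 or on the activated arene. The same fallback applies if the substitution at the hindered C5 in step 10 proves too slow. It sets out from 13, returns at 18 and replaces the sulfur relay by an oxygen relay. Dehydration of 13 (Burgess reagent) gives the 2-allyl dienone F4. Nucleophilic epoxidation (t-BuOOH, DBU) of the less substituted C5=C6 enone gives the epoxy ketone F5. Pd(0)-catalysed isomerisation (Pd(PPh3)4, dppe, toluene, 80 °C) gives the enolised 1,3-dione F6, and O-methylation with TMSCHN2 gives 18. The price is that the O-methylation is not regiospecific, so 18 would have to be separated from its enol-ether regioisomer.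

Further compounds
F1 | step 6 | (3S,4R)-4-methoxy-4-[(2R)-1-(3-methoxy-4-triisopropylsilyloxyphenyl)propan-2-yl]-3-(4,4,5,5-tetramethyl-1,3,2-dioxaborolan-2-yl)cyclohex-5-en-1-one | O=C1C[C@H](B2OC(C)(C)C(C)(C)O2)[C@@](OC)([C@H](C)Cc2ccc(O[Si](C(C)C)(C(C)C)C(C)C)c(OC)c2)C=C1
F2 | step 5 | 4-hydroperoxy-4-[(2R)-1-(3-methoxy-4-triisopropylsilyloxyphenyl)propan-2-yl]cyclohexa-2,5-dien-1-one | OOC1([C@H](C)Cc2ccc(O[Si](C(C)C)(C(C)C)C(C)C)c(OC)c2)C=CC(=O)C=C1
F3 | step 5 | 4-hydroxy-4-[(2R)-1-(3-methoxy-4-triisopropylsilyloxyphenyl)propan-2-yl]cyclohexa-2,5-dien-1-one | OC1([C@H](C)Cc2ccc(O[Si](C(C)C)(C(C)C)C(C)C)c(OC)c2)C=CC(=O)C=C1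
F4 | step 8 | (4R)-2-allyl-4-methoxy-4-[(2R)-1-(3-methoxy-4-triisopropylsilyloxyphenyl)propan-2-yl]cyclohexa-2,5-dien-1-one | C=CCC1=C[C@@](OC)([C@H](C)Cc2ccc(O[Si](C(C)C)(C(C)C)C(C)C)c(OC)c2)C=CC1=O
F5 | step 8 | 5,6-epoxide of F4 (epoxide face not controlled, C4 as in F4) | C=CCC1=C[C@@](OC)([C@H](C)Cc2ccc(O[Si](C(C)C)(C(C)C)C(C)C)c(OC)c2)C2OC2C1=O
F6 | step 8 | (4S)-2-allyl-5-hydroxy-4-methoxy-4-[(2R)-1-(3-methoxy-4-triisopropylsilyloxyphenyl)propan-2-yl]cyclohexa-2,5-dien-1-one (enol form of the 1,5-dione) | C=CCC1=C[C@@](OC)([C@H](C)Cc2ccc(O[Si](C(C)C)(C(C)C)C(C)C)c(OC)c2)C(O)=CC1=O
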